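(The readings stem from a simulated flask for an exercise, noise included.)

No rate constant is given for this flask, but a crossing concentration of J can be read from the books of L.

| setting | Wednesday's | Saturday's | Tuesday's | east | south-west | west | south-east | south |
|---|---|---|---|---|---|---|---|---|
| L | 0.020 M | 0.020 M | 0.020 M | 0.020 M | 0.020 M | 0.020 M | 0.020 M | 0.020 M |
| J | 0.94 mM | 8.3 mM | 95 mM | 1.00 mM | 3.00 mM | 10.0 mM | 25.0 mM | 80.0 mM |
| D | 10 µM | 10 µM | 10 µM | 10 µM | 10 µM | 10 µM | 10 µM | 10 µM |
| remark | run made earlier | run made earlier | run made earlier |  |  |  |  |  |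
| time |  |  |  | 2.0 min | 2.0 min | 2.0 min | 2.0 min | 2.0 min |

| run | time / s | G / % | L / % |
|---|---|---|---|
| Wednesday's | 10.0 | 60.7 | 36.1 |
| Wednesday's | 20.0 | 84.3 | 11.1 |
| Wednesday's | 30.0 | 91.2 | 4.8 |
| Wednesday's | 60.0 | 93.7 | 1.5 |
| Wednesday's | 120 | 95.0 | 0.7 |
| Saturday's | 10.0 | 52.3 | 17.6 |
| Saturday's | 30.0 | 65.9 | 2.1 |
| Saturday's | 60.0 | 66.3 | 0.9 |
| Saturday's | 80.0 | 66.6 | 0 |
| Saturday's | 120 | 66.7 | 0 |
| Tuesday's | 10.0 | 10.5 | 0.6 |
| Tuesday's | 30.0 | 11.4 | 0 |
| Tuesday's | 60.0 | 11.6 | 0 |
| Tuesday's | 80.0 | 11.1 | 0 |
| Tuesday's | 120 | 11.3 | 0 |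

(each reading ± 0.3 percentage points)

- the numbers in the tables scatter with a standard deviation of 0.3 percentage points
- "hardly changes" means that all values lie within two and a half points (for a concentration: within two and a half percent of the largest)

* amount of G at the end, in percent of the L charged for east, south-west, west, south-east, south, in this order
* how the row runs (rises, then falls / rises all the way / falls all the way / falls, then rises / hardly changes)

Each mole of L charged stands in one of three entries: L left, G, or missing. In Saturday's run at 120 s, L reads 0 % and G 66.7 %, and the missing entry is 6.66 mM against 8.3 mM of J charged. In Wednesday's run the missing entry is 0.860 mM, less than the 0.94 mM of J. In Tuesday's run it is 17.7 mM, less than the 95 mM of J. The reckoning supposes that the missing L is lost one to one with J.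

Suppose L splits at each moment between G and the loss in the ratio J×/J, with J× constant. Then G = J× ln(J₀/J), where J₀ is the J charged and J the J left. Saturday's books leave 1.64 mM of J and give 8.23 mM. This is the crossing J×, the concentration of J at which L goes equally to both routes; J×/J is the selectivity factor. Tuesday's books read 10.9 mM, so the reading is higher at the higher charge of J.

This reckoning, separate from the forecast, takes Saturday's crossing for west, with 10.0 mM of J. The books close when G plus the J spent equals 20 mM. With the whole charge of J spent, G is 10.0 mM. Putting G back through the crossing gives 12.97 mM, then 12.07 mM, then 12.31 mM, then 12.24 mM, then 12.26 mM, which is 61.3 % of the L charged.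

The forecast holds that “the shortfall tracks J”. It gives 94.8 %, 86.5 %, 61.5 %, 35 % and 13.2 %, and the row falls all the way. Its value for west is higher than this reckoning's.

The flasks end at 94.8 %, 86.0 %, 61.5 %, 35.2 % and 13.1 %, and the row falls all the way.

    L + D → G + D, rate k1*[L]^1.5*[D]/(1 + ([L]/Kh1)^1.5) (4.30 mM, k = 6.50 × 10⁵ M⁻¹·⁵ s⁻¹)
    L + J → E (k = 13.0 M⁻¹ s⁻¹)
    2 D → Q (k = 2800 M⁻¹ s⁻¹)

At the start of east, the step from L to G uses L 6.4 times as fast as the step from L + J to E, which puts the crossing there at 6.41 mM. Over the whole run, the end values of west give a crossing of 8.36 mM, and those of south give 10.7 mM.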